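## Retrosynthetic overview
1. C7: the benzylic acetate comes from the (8R)-α-aryloxy aryl ketone. Hydride is delivered to C7 under Felkin–Anh control and the alkoxide is trapped with Ac2O in the same flask.
2. C8–O: the α-aryloxy ketone comes from an (S)-α-hydroxy ketone and (Z)-isoeugenol by Mitsunobu etherification with inversion.
3. C7–C8 (key bond): the (S)-α-hydroxy ketone comes from veratraldehyde and acetaldehyde. Veratraldehyde reacts as a veratroyl anion (thiamine Breslow enaminol inside an (S)-selective carboligase). Two carbonyl carbons are joined without masking groups, and C8 is set as the bond forms.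
4. (Z)-Isoeugenol comes from 4-bromoguaiacol and (Z)-propenylboronic acid by stereoretentive Suzuki coupling.
5. No ring is formed; both benzene rings are bought intact.

Assumption: C7 is the benzylic carbon and C8 the ether-bearing carbon; CIP analysis of the SMILES gives (7R,8R), the threo series with a Z alkene; the recombinant carboligase counts as a catalyst.

## Route

Step 1
Reactants: 1 3,4-dimethoxybenzaldehyde (veratraldehyde); 2 acetaldehyde
Product: 4 (S)-1-(3,4-dimethoxyphenyl)-2-hydroxypropan-1-one, via ThDP-bound Breslow enaminol 3 (not isolated)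
Conditions: benzoylformate decarboxylase (P. putida, L476Q variant, cell extract), ThDP (0.5 mM), MgSO4 (2.5 mM), KPi buffer pH 7.0/DMSO 4:1, 2 in excess (fed), 30 °C; EtOAc extraction, recrystallisation
Reagents that add atoms: none
Why: This is a ThDP-dependent enzymatic cross-benzoin (acyloin) carboligation in which the cofactor ylide adds to 1, the resulting Breslow enaminol 3 acts as a veratroyl anion and attacks the carbonyl carbon of 2, and the enzyme's small S-pocket holds the methyl group of 2 antiparallel to the donor so that one aldehyde face is exposed and C8 forms as (S), with methoxy-substituted benzaldehydes lying within the known donor range of this enzyme.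

Step 2
Reactants: 5 4-bromo-2-methoxyphenol; 6 (Z)-prop-1-en-1-ylboronic acid
Product: 7 (Z)-isoeugenol (2-methoxy-4-[(Z)-prop-1-en-1-yl]phenol)
Conditions: Pd(PPh3)4 (3 mol %), K2CO3, 1,4-dioxane/H2O 4:1, 80 °C
Reagents that add atoms: none
Why: This is a Suzuki–Miyaura coupling in which transmetalation and reductive elimination both retain alkenyl geometry, so the Z configuration of 6 is carried into 7 and the free phenol is tolerated as its phenoxide.

Step 3
Reactants: 4 (S)-1-(3,4-dimethoxyphenyl)-2-hydroxypropan-1-one; 7 (Z)-isoeugenol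
Product: 9 (R)-1-(3,4-dimethoxyphenyl)-2-{2-methoxy-4-[(Z)-prop-1-en-1-yl]phenoxy}propan-1-one, via oxyphosphonium aryloxide ion pair 8 (not isolated)
Conditions: PPh3, DIAD, toluene, 0 °C to rt
Reagents that add atoms: none
Why: This is a Mitsunobu etherification in which the carbinol of 4 is activated as oxyphosphonium ion 8 and displaced by the phenoxide of 7 (pKa about 10) in an SN2 step accelerated by the adjacent carbonyl, inverting C8 from (S) to (R) in a medium too weakly basic to enolise the ketone.

Step 4
Reactants: 9 (R)-1-(3,4-dimethoxyphenyl)-2-{2-methoxy-4-[(Z)-prop-1-en-1-yl]phenoxy}propan-1-one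
Product: 11 ligraminol C [(1R,2R)-1-(3,4-dimethoxyphenyl)-2-{2-methoxy-4-[(Z)-prop-1-en-1-yl]phenoxy}propyl acetate], via potassium threo-alkoxide 10 (not isolated)
Conditions: K-Selectride (1.1 equiv), THF, −78 °C; then Ac2O (3 equiv), DMAP (cat.), −78 to 0 °C; pH 7 buffer, chromatography
Reagents that add atoms: acetic anhydride CC(=O)OC(C)=O
Why: This is a polar Felkin–Anh-controlled ketone reduction followed by in-flask O-acetylation, where the bulky hydride, the poorly chelating K+ and the weakly Lewis-basic aryl ether oxygen place the C8–OAr bond anti to the incoming hydride, which passes the C8–H side to give the (7R) alkoxide 10 of the threo series, and Ac2O then acylates oxygen without touching either stereocenter or the Z alkene.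

## Compound list
1 | 3,4-dimethoxybenzaldehyde (veratraldehyde) | COc1ccc(C=O)cc1OC | starting material
2 | acetaldehyde | CC=O | starting material
3 | Breslow enaminol of veratraldehyde on thiamine diphosphate (enzyme-bound, cofactor catalytic) | Cc1ncc(CN2C(C)=C(CCOP(=O)(O)OP(=O)(O)O)SC2=C(O)c2ccc(OC)c(OC)c2)c(N)n1 | intermediate
4 | (S)-1-(3,4-dimethoxyphenyl)-2-hydroxypropan-1-one | C[C@H](O)C(=O)c1ccc(OC)c(OC)c1 | intermediate
5 | 4-bromo-2-methoxyphenol | COc1cc(Br)ccc1O | starting material
6 | (Z)-prop-1-en-1-ylboronic acid | C/C=C\B(O)O | starting material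
7 | (Z)-isoeugenol, 2-methoxy-4-[(Z)-prop-1-en-1-yl]phenol | C/C=C\c1ccc(O)c(OC)c1 | intermediate
8 | {[(S)-1-(3,4-dimethoxyphenyl)-1-oxopropan-2-yl]oxy}triphenylphosphonium 2-methoxy-4-[(Z)-prop-1-en-1-yl]phenoxide | C[C@H](O[P+](c1ccccc1)(c1ccccc1)c1ccccc1)C(=O)c1ccc(OC)c(OC)c1.[O-]c1ccc(/C=C\C)cc1OC | intermediate
9 | (R)-1-(3,4-dimethoxyphenyl)-2-{2-methoxy-4-[(Z)-prop-1-en-1-yl]phenoxy}propan-1-one | C/C=C\c1ccc(O[C@H](C)C(=O)c2ccc(OC)c(OC)c2)c(OC)c1 | intermediate
10 | potassium (1R,2R)-1-(3,4-dimethoxyphenyl)-2-{2-methoxy-4-[(Z)-prop-1-en-1-yl]phenoxy}propan-1-olate | C/C=C\c1ccc(O[C@H](C)[C@H]([O-])c2ccc(OC)c(OC)c2)c(OC)c1.[K+] | intermediate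
11 | ligraminol C, (1R,2R)-1-(3,4-dimethoxyphenyl)-2-{2-methoxy-4-[(Z)-prop-1-en-1-yl]phenoxy}propyl acetate | C/C=C\c1ccc(O[C@H](C)[C@H](OC(C)=O)c2ccc(OC)c(OC)c2)c(OC)c1 | target

## Step count and risks
Total step count: 4. Longest linear sequence: 3 (steps 1, 3, 4; the branch through steps 2, 3, 4 is also 3).

**Step 1.** The electron-rich, para-alkoxy donor may be turned over slowly by the enzyme, or the ee may be too low.
- The fallback sets out from 1 and 2 and keeps the same acyl-anion bond construction without stereocontrol.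
- A thiazolium-derived N-heterocyclic carbene (3-benzyl-5-(2-hydroxyethyl)-4-methylthiazolium chloride, Cs2CO3, THF, excess acetaldehyde) gives racemic 1-(3,4-dimethoxyphenyl)-2-hydroxypropan-1-one F1.
- A lipase kinetic resolution (Candida antarctica lipase B, vinyl acetate, MTBE) then acetylates the (R)-enantiomer to (R)-1-(3,4-dimethoxyphenyl)-1-oxopropan-2-yl acetate F2.
- The unreacted (S)-alcohol (at most 50 %) is separated on silica, and the route is rejoined at 4.

**Step 4.** Chelation could leak to the erythro isomer, the basic hydride could enolise the ketone, or the borane-associated alkoxide could acetylate slowly.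
- The fallback sets out from 9 and replaces substrate control with catalyst control.
- Noyori–Ikariya transfer hydrogenation uses RuCl[(S,S)-TsDPEN](p-cymene) in HCO2H/Et3N 5:2 at rt. This is the catalyst/substrate pairing that turns benzoin into (R,R)-hydrobenzoin.
- It gives the isolated alcohol (1R,2R)-1-(3,4-dimethoxyphenyl)-2-{2-methoxy-4-[(Z)-prop-1-en-1-yl]phenoxy}propan-1-ol F4.
- Separate acetylation (Ac2O, pyridine, DMAP) rejoins the route at 11.

**Step 3.** The stereocenter next to the carbonyl could partly racemise, or elimination to the aryl vinyl ketone could compete.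
- The fallback sets out from 4 and separates activation from displacement.
- MsCl and Et3N in CH2Cl2 at −20 °C give (S)-1-(3,4-dimethoxyphenyl)-1-oxopropan-2-yl methanesulfonate F3, with the C–O bond untouched.
- F3 is displaced with inversion by the preformed potassium phenoxide of 7 (K2CO3, acetone, rt), and the route is rejoined at 9.

## Further compounds
F1 | step 1 | racemic 1-(3,4-dimethoxyphenyl)-2-hydroxypropan-1-one | CC(O)C(=O)c1ccc(OC)c(OC)c1
F2 | step 1 | (R)-1-(3,4-dimethoxyphenyl)-1-oxopropan-2-yl acetate | C[C@@H](OC(C)=O)C(=O)c1ccc(OC)c(OC)c1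
F3 | step 3 | (S)-1-(3,4-dimethoxyphenyl)-1-oxopropan-2-yl methanesulfonate | C[C@H](OS(C)(=O)=O)C(=O)c1ccc(OC)c(OC)c1
F4 | step 4 | (1R,2R)-1-(3,4-dimethoxyphenyl)-2-{2-methoxy-4-[(Z)-prop-1-en-1-yl]phenoxy}propan-1-ol | C/C=C\c1ccc(O[C@H](C)[C@H](O)c2ccc(OC)c(OC)c2)c(OC)c1
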